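## Retrosynthetic overview

- The target is reached by exo-selective dehydration of its 8α-hydroxy precursor (C8=C17 formed last, no ring formed).
- That precursor comes from one proton-initiated cation–olefin cascade on the complete acyclic C20 chain, methyl (5S)-5-acetoxygeranylgeranoate. Ring A closes first (C4–C5), then ring B (C9–C10), and the C11 acetate captures C8.
- The C11 stereocentre is the only source of chirality and is meant to set C5, C8, C9 and C10.
- The acyclic acetate comes from acetylation of the product of a catalytic asymmetric vinylogous Mukaiyama aldol between (2E,6E)-farnesal and the silyl dienolate of methyl 3-methylbut-2-enoate (C11–C12 bond, C11 centre, 13E enoate).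
- Farnesal comes from (2E,6E)-farnesol; the dienolate from methyl 3-methylbut-2-enoate.

Convention and assumption: ring compounds carry labdane numbering and acyclic ones hexadecatetraenoate numbering; the (S,S) catalyst in step 3 is written on the premise that its (R,R) antipode attacks the Re face of aldehydes, and whichever antipode gives Si-face attack is the one used.

## Route

Step 1
Reactants: 1 methyl 3-methylbut-2-enoate
Product: 3 tert-butyl{[(1Z)-1-methoxy-3-methylbuta-1,3-dien-1-yl]oxy}dimethylsilane, via lithium dienolate 2 (not isolated)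
Conditions: LiN(i-Pr)2 (LDA, commercial solution, 1.1 equiv), THF, −78 °C; then TBSCl, DMPU, −78 °C → rt; distillation
Reagents that add atoms: lithium diisopropylamide, [Li+].CC(C)[N-]C(C)C (lithium of intermediate 2 only); tert-butyldimethylsilyl chloride, CC(C)(C)[Si](C)(C)Cl
Why: Kinetic γ-deprotonation of the enoate gives the extended lithium dienolate, which TBSCl silylates on oxygen (silyl ketene acetal formation); no stereocentre is formed and the ketene acetal geometry is lost in step 3.

Step 2
Reactants: 4 (2E,6E)-farnesol
Product: 5 (2E,6E)-farnesal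
Conditions: activated MnO2 (15 equiv), hexane, rt
Reagents that add atoms: none
Why: MnO2 oxidises the allylic alcohol chemoselectively to the enal without over-oxidation and without E/Z scrambling (allylic alcohol oxidation).

Step 3
Reactants: 5 (2E,6E)-farnesal; 3 silyl dienolate
Product: 7 methyl (2E,5S,6E,10E)-5-hydroxy-3,7,11,15-tetramethylhexadeca-2,6,10,14-tetraenoate, via trichlorosilyl ether 6 (not isolated)
Conditions: SiCl4 (1.1 equiv), (S,S)-N,N'-(pentane-1,5-diyl)bis[N,3,5-trimethyl-3,5-dihydro-4H-dinaphtho[2,1-d:1',2'-f][1,3,2]diazaphosphepin-4-amine 4-oxide] (2 mol %), i-Pr2NEt (10 mol %), CH2Cl2, −78 °C; then sat. aq. NaHCO3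
Reagents that add atoms: silicon tetrachloride, Cl[Si](Cl)(Cl)Cl (SiCl3 group of intermediate 6 only)
Why: Catalytic enantioselective vinylogous Mukaiyama aldol (Lewis-base activation of SiCl4): the chiral phosphoramide-bound trichlorosilyl cation activates the enal for 1,2-addition, and the dienolate attacks through its γ-carbon on the Si face, which sets 5S (the later C11) and delivers the E enoate.

Step 4
Reactants: 7 methyl (2E,5S,6E,10E)-5-hydroxy-3,7,11,15-tetramethylhexadeca-2,6,10,14-tetraenoate
Product: 8 methyl (2E,5S,6E,10E)-5-acetoxy-3,7,11,15-tetramethylhexadeca-2,6,10,14-tetraenoate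
Conditions: Ac2O, pyridine, 4-(dimethylamino)pyridine (5 mol %), CH2Cl2, 0 °C → rt
Reagents that add atoms: acetic anhydride, CC(=O)OC(C)=O
Why: Nucleophile-catalysed acylation of the secondary allylic alcohol; the stereocentre is not touched and the mild base avoids E1cB loss of the δ-oxygen.

Step 5
Reactants: 8 methyl (2E,5S,6E,10E)-5-acetoxy-3,7,11,15-tetramethylhexadeca-2,6,10,14-tetraenoate
Product: 10 methyl (2E,5S)-5-acetoxy-5-[(1S,2R,4aS,8aS)-2-hydroxy-2,5,5,8a-tetramethyldecahydronaphthalen-1-yl]-3-methylpent-2-enoate (methyl (11S,13E)-11-acetoxy-8α-hydroxylabd-13-en-15-oate), via dioxanylium fluorosulfate 9 (not isolated)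
Conditions: FSO3H (1.2 equiv), 2-nitropropane/CH2Cl2 (1:1), −78 °C, 30 min; then sat. aq. NaHCO3, −78 °C → rt; chromatography
Reagents that add atoms: fluorosulfonic acid, OS(=O)(=O)F (counter-ion of intermediate 9 only); water, O
Why: Proposed new method: Markovnikov protonation of the terminal 14,15-alkene (the 6,7- and 2,3-alkenes are deactivated by the allylic acetoxy and ester groups) starts a chair–chair cation–olefin bicyclisation of the all-E chain in which the two anti additions (Stork–Eschenmoser) give the trans-decalin with an equatorial C9 side chain, and the C8 cation is taken anti by the acetate carbonyl oxygen as a trans-fused 2-methyl-1,3-dioxan-2-ylium ion 9 whose chair tolerates the C12 chain only equatorial (H-11 eclipsing C17, minimal allylic 1,3-strain, attack on C9 anti to the C–O bond), which for the 11S substrate means the 5S,8R,9S,10S folding, so C11 sets the four new stereocentres and the wrong folding can only give separable diastereomers; the bicarbonate quench opens the ortho-acid to the tertiary alcohol and leaves the ester on the secondary oxygen; the closest known chemistry is the low-temperature superacid cyclisation of polyprenyl acetates and of homofarnesic acid (carbonyl-oxygen termination) together with acetate or carbonate neighbouring-group capture in cation–olefin cyclisations, and the acid is kept near one equivalent so that the acetate stays free to capture C8 and is not ionised.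

Step 6
Reactants: 10 methyl (11S,13E)-11-acetoxy-8α-hydroxylabd-13-en-15-oate
Product: 12 methyl (2E,5S)-5-acetoxy-3-methyl-5-[(1S,4aS,8aS)-5,5,8a-trimethyl-2-methylidenedecahydronaphthalen-1-yl]pent-2-enoate (methyl (11S,13E)-11-acetoxylabda-8(17),13-dien-15-oate, the target), via chlorosulfite 11 (not isolated)
Conditions: SOCl2 (1.5 equiv), pyridine (6 equiv), CH2Cl2, −78 °C → −40 °C
Reagents that add atoms: thionyl chloride, O=S(Cl)Cl (in intermediate 11 only)
Why: The equatorial 8α-chlorosulfite has no anti-periplanar ring hydrogen, so the pyridine-mediated E2 elimination at low temperature takes a C17 methyl hydrogen and gives the exocyclic alkene (regioselective dehydration of a tertiary alcohol); no stereocentre is touched.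

## Compound list

1 | methyl 3-methylbut-2-enoate | COC(=O)C=C(C)C | starting material
2 | lithium 1-methoxy-3-methylbuta-1,3-dien-1-olate (lithium dienolate) | C=C(C)/C=C(/OC)[O-].[Li+] | intermediate (not isolated)
3 | tert-butyl{[(1Z)-1-methoxy-3-methylbuta-1,3-dien-1-yl]oxy}dimethylsilane (silyl dienolate; geometry drawn is the expected major one and is immaterial) | C=C(C)/C=C(/OC)O[Si](C)(C)C(C)(C)C | intermediate
4 | (2E,6E)-farnesol | CC(C)=CCC/C(C)=C/CC/C(C)=C/CO | starting material
5 | (2E,6E)-farnesal | CC(C)=CCC/C(C)=C/CC/C(C)=C/C=O | intermediate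
6 | methyl (2E,5S,6E,10E)-3,7,11,15-tetramethyl-5-(trichlorosilyloxy)hexadeca-2,6,10,14-tetraenoate (trichlorosilyl ether) | CC(C)=CCC/C(C)=C/CC/C(C)=C/[C@@H](O[Si](Cl)(Cl)Cl)C/C(C)=C/C(=O)OC | intermediate (not isolated)
7 | methyl (2E,5S,6E,10E)-5-hydroxy-3,7,11,15-tetramethylhexadeca-2,6,10,14-tetraenoate | CC(C)=CCC/C(C)=C/CC/C(C)=C/[C@@H](O)C/C(C)=C/C(=O)OC | intermediate
8 | methyl (2E,5S,6E,10E)-5-acetoxy-3,7,11,15-tetramethylhexadeca-2,6,10,14-tetraenoate | CC(C)=CCC/C(C)=C/CC/C(C)=C/[C@@H](OC(C)=O)C/C(C)=C/C(=O)OC | intermediate
9 | trans-fused 2-methyl-1,3-dioxan-2-ylium ion bridging O-8 and O-11 of the labdane (5S,8R,9S,10S,11S), fluorosulfate salt | C[C@@]12CC[C@H]3C(C)(C)CCC[C@]3(C)[C@H]1[C@H](C/C(C)=C/C(=O)OC)OC(C)=[O+]2.[O-]S(=O)(=O)F | intermediate (not isolated)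
10 | methyl (11S,13E)-11-acetoxy-8α-hydroxylabd-13-en-15-oate (5S,8R,9S,10S,11S) | C[C@@]1(O)CC[C@H]2C(C)(C)CCC[C@]2(C)[C@H]1[C@H](C/C(C)=C/C(=O)OC)OC(C)=O | intermediate
11 | 8α-chlorosulfite of 10 | C[C@@]1(OS(=O)Cl)CC[C@H]2C(C)(C)CCC[C@]2(C)[C@H]1[C@H](C/C(C)=C/C(=O)OC)OC(C)=O | intermediate (not isolated)
12 | methyl (11S,13E)-11-acetoxylabda-8(17),13-dien-15-oate (5S,9S,10S,11S) | C=C1CC[C@H]2C(C)(C)CCC[C@]2(C)[C@H]1[C@H](C/C(C)=C/C(=O)OC)OC(C)=O | target

## Step count and risks

Total steps: 6. Longest linear sequence: 5 steps (4 → 5 → 7 → 8 → 10 → 12); step 1 is a one-step side branch.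

The three steps most likely to fail:

**Step 5 (bicyclisation).** The risks are ionisation of the allylic acetate by the acid, protonation of the 10,11-alkene instead of the terminal one, and weak control over ring A if the two rings close stepwise. In that last case at most half of the material is matched; the mismatched folding gives diastereomers that chromatography removes, so the enantiomeric purity of 10 is not at stake, only the yield. The fallback gives up protonation as the initiating event and starts the cascade by electrophilic mercuration, followed by a separate reductive removal of the metal. It sets out from 8: Hg(OTf)2·PhNMe2 (1.2 equiv, MeNO2, −20 °C) adds to the terminal, least hindered alkene with no free superacid present, so the allylic acetate is not ionised. The same chair–chair closure and acetate capture follow, and work-up with aqueous NaCl/NaHCO3 gives methyl (11S,13E)-11-acetoxy-3β-(chloromercurio)-8α-hydroxylabd-13-en-15-oate F1. NaBH4 (THF/H2O, 0 °C) then replaces C–Hg by C–H, and the sequence comes back to the route at 10.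

**Step 3 (asymmetric vinylogous aldol).** The risk is that a β,β-disubstituted enal such as farnesal gives low enantioselectivity or conversion with this catalyst system. The fallback replaces catalytic asymmetric C–C bond formation by a racemic coupling and a kinetic resolution. It sets out from 5 and 3: BF3·OEt2 (1.1 equiv, CH2Cl2, −78 °C) gives racemic methyl (2E,6E,10E)-5-hydroxy-3,7,11,15-tetramethylhexadeca-2,6,10,14-tetraenoate F2. A Sharpless kinetic resolution (Ti(OiPr)4, D-(−)-diisopropyl tartrate, t-BuOOH, 4 Å sieves, CH2Cl2, −20 °C, run to about 60 % conversion because the methyl group cis to the carbinol lowers the rate ratio) epoxidises the 5R enantiomer to methyl (2E,5R,6S,7S)-6,7-epoxy-5-hydroxy-3,7,11,15-tetramethylhexadeca-2,10,14-trienoate F3. The unreacted 5S alcohol is 7, where the fallback rejoins the route; only the allylic-alcohol alkene is epoxidised.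

**Step 6 (exo-selective dehydration).** The risks are E1 leakage to the 7- and 8(9)-alkenes, and participation of the 11-acetate in ionisation of the chlorosulfite, which would return 10. The fallback changes the elimination from an ionic E2 to a thermal syn-elimination. It sets out from 10: acetylation of the tertiary alcohol (AcCl, N,N-dimethylaniline, CH2Cl2, 40 °C) gives methyl (11S,13E)-8α,11-diacetoxylabd-13-en-15-oate F4. Flash vacuum thermolysis (about 350 °C, 0.1 mbar, base-free so that the δ-acetoxy enoate is not eliminated) expels acetic acid from the tertiary acetate through the cyclic ester-pyrolysis transition state, which favours the three methyl hydrogens, and the fallback comes back to the route at 12.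

## Further compounds

F1 | step 5 | methyl (11S,13E)-11-acetoxy-3β-(chloromercurio)-8α-hydroxylabd-13-en-15-oate | C[C@@]1(O)CC[C@H]2C(C)(C)[C@@H]([Hg]Cl)CC[C@]2(C)[C@H]1[C@H](C/C(C)=C/C(=O)OC)OC(C)=O
F2 | step 3 | racemic methyl (2E,6E,10E)-5-hydroxy-3,7,11,15-tetramethylhexadeca-2,6,10,14-tetraenoate | CC(C)=CCC/C(C)=C/CC/C(C)=C/C(O)C/C(C)=C/C(=O)OC
F3 | step 3 | methyl (2E,5R,6S,7S)-6,7-epoxy-5-hydroxy-3,7,11,15-tetramethylhexadeca-2,10,14-trienoate | CC(C)=CCC/C(C)=C/CC[C@]1(C)O[C@H]1[C@H](O)C/C(C)=C/C(=O)OC
F4 | step 6 | methyl (11S,13E)-8α,11-diacetoxylabd-13-en-15-oate | C[C@@]1(OC(C)=O)CC[C@H]2C(C)(C)CCC[C@]2(C)[C@H]1[C@H](C/C(C)=C/C(=O)OC)OC(C)=O
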